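**Strategy.** Everything rests on disconnecting the bond between the β-carbon (C3) of the 2-(hydroxymethyl)propenoate linker and C1 of the hydroxymethyl-cyclohexene ring. Step 15 exploits the 1,4-relationship between that ring carbon and the hydroxymethyl oxygen across the ring C2=C3 double bond: palladium-catalysed anti-SN2′ opening of a cryptone-derived spiro vinyl oxirane by an (E)-alkenyl boronate forms the bond, sets C1 cis to the isopropyl group, transposes the alkene and releases the CH2OH in one operation. The boronate partner is the finished benzoxepinone half, built from the same (R)-cryptone by reductive conjugate alkenylation, Corey–Chaykovsky epoxidation and carboxylate ring opening.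

Key step: step 15

Remark: in step 5 the (R)-configured prolinol ether is assumed, from the steric-shielding enamine model, to give the (R)-aldehyde; the antipodal catalyst would be used if the sense proves opposite.

Locants C1–C4 in the descriptive names of 12–17 follow cryptone numbering (C1 = former carbonyl carbon, C3 = former β-carbon, C4 = isopropyl carbon).

Step 1
Reactants: 1 ethyl 2-(hydroxymethyl)acrylate
Product: 2 ethyl 2-{[(tert-butyldimethylsilyl)oxy]methyl}acrylate
Conditions: TBSCl, imidazole, CH2Cl2, 0 °C to rt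
Reagents that add atoms: tert-butyldimethylsilyl chloride, CC(C)(C)[Si](C)(C)Cl
Why: Imidazole-mediated silylation of the only hydroxyl gives the silyl ether, which keeps the alcohol from closing onto the vicinal dibromide formed in step 2.

Step 2
Reactants: 2 ethyl 2-{[(tert-butyldimethylsilyl)oxy]methyl}acrylate
Product: 4 ethyl (E)-3-bromo-2-{[(tert-butyldimethylsilyl)oxy]methyl}acrylate, via dibromide 3 (not isolated)
Conditions: Br2, CH2Cl2, 0 °C; then DBU, 0 °C to rt
Reagents that add atoms: bromine, BrBr
Why: Electrophilic bromination of the acrylate followed by E2 dehydrobromination (loss of the more acidic BrCH2 proton) should give the bromoalkene with bromine trans to the ester, by analogy with the bromination–dehydrobromination of methacrylates.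

Step 3
Reactants: 4 ethyl (E)-3-bromo-2-{[(tert-butyldimethylsilyl)oxy]methyl}acrylate
Product: 5 (E)-3-bromo-2-{[(tert-butyldimethylsilyl)oxy]methyl}acrylic acid
Conditions: LiOH, THF/H2O, 0 °C to rt; then cold 1 M HCl to pH 4
Reagents that add atoms: lithium hydroxide, [Li+].[OH-]
Why: Saponification of the ethyl ester should leave the silyl ether and the vinyl bromide intact, since the carboxylate formed is a poor acceptor for addition–elimination.

Step 4
Reactants: 5 (E)-3-bromo-2-{[(tert-butyldimethylsilyl)oxy]methyl}acrylic acid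
Product: 6 2-(trimethylsilyl)ethyl (E)-3-bromo-2-{[(tert-butyldimethylsilyl)oxy]methyl}acrylate
Conditions: 2-(trimethylsilyl)ethanol, DCC, DMAP (cat.), CH2Cl2, 0 °C to rt
Reagents that add atoms: 2-(trimethylsilyl)ethanol, C[Si](C)(C)CCO
Why: Steglich esterification installs the fluoride-labile 2-(trimethylsilyl)ethyl ester that masks the future free acid until the last step.

Step 5
Reactants: 7 3-methylbutanal; 8 but-3-en-2-one
Product: 10 (R)-4-isopropylcyclohex-2-en-1-one, via keto aldehyde 9 (not isolated)
Conditions: (R)-2-(methoxydiphenylmethyl)pyrrolidine (5 mol %), ethyl 3,4-dihydroxybenzoate (20 mol %), neat, 4 °C; then LiOH, iPrOH, rt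
Reagents that add atoms: none
Why: Enamine-mediated Michael addition, in which the diarylmethyl group shields one enamine face and should set the (R) centre, is followed by intramolecular aldol condensation (Robinson-type annulation).

Step 6
Reactants: 10 (R)-4-isopropylcyclohex-2-en-1-one
Product: 11 (3S,6R)-6-isopropyl-1-oxaspiro[2.5]oct-4-ene
Conditions: Me3S+ I−, KN(SiMe3)2, THF, −10 °C to 0 °C
Reagents that add atoms: trimethylsulfonium iodide, C[S+](C)C.[I-]
Why: Corey–Chaykovsky epoxidation with the unstabilised sulfonium ylide adds 1,2 to the enone, and axial attack on the half-chair with pseudo-equatorial isopropyl should place the oxirane oxygen trans to isopropyl at the new spiro centre.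

Step 7
Reactants: 10 (R)-4-isopropylcyclohex-2-en-1-one; 6 2-(trimethylsilyl)ethyl (E)-3-bromo-2-{[(tert-butyldimethylsilyl)oxy]methyl}acrylate
Product: 12 2-(trimethylsilyl)ethyl (E)-2-{[(tert-butyldimethylsilyl)oxy]methyl}-3-[(3S,4R)-4-isopropyl-1-(triethylsilyloxy)cyclohex-1-en-3-yl]acrylate
Conditions: NiCl2(dme) (10 mol %), neocuproine (10 mol %), Mn powder, Et3SiCl, DMF, rt
Reagents that add atoms: chlorotriethylsilane, CC[Si](CC)(CC)Cl
Why: Nickel-catalysed reductive conjugate addition (cross-electrophile coupling of an alkenyl bromide with an enone, silyl chloride as trap, Mn as reductant) should deliver the alkenyl group anti to the adjacent isopropyl group with retention of the (E) geometry and trap the regiodefined enolate as its silyl ether.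

Step 8
Reactants: 12 the triethylsilyl enol ether
Product: 13 2-(trimethylsilyl)ethyl (E)-2-{[(tert-butyldimethylsilyl)oxy]methyl}-3-[(2R,3S,4R)-2-(dimethoxymethyl)-4-isopropyl-1-oxocyclohex-3-yl]acrylate
Conditions: HC(OMe)3, TMSOTf (10 mol %), CH2Cl2, −78 °C
Reagents that add atoms: trimethyl orthoformate, COC(OC)OC
Why: Mukaiyama-type addition of the silyl enol ether to the dimethoxycarbenium ion introduces the future lactone carbon as a non-acidifying acetal, anti to the neighbouring alkenyl group (the all-equatorial and also thermodynamic epimer).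

Step 9
Reactants: 13 the acetal ketone
Product: 14 (1S,2S,3S,4R)-spiro-oxirane of 13 (oxirane oxygen equatorial and trans to the C2 acetal; CH2 axial)
Conditions: Me3S+ I−, KN(SiMe3)2, THF, −10 °C to 0 °C
Reagents that add atoms: trimethylsulfonium iodide, C[S+](C)C.[I-]
Why: Corey–Chaykovsky epoxidation by axial delivery of the ylide methylene to the ketone should give the spiro-oxirane with equatorial oxygen, which fixes the configuration of the future tertiary carbinol.

Step 10
Reactants: 14 the spiro-oxirane; 5 (E)-3-bromo-2-{[(tert-butyldimethylsilyl)oxy]methyl}acrylic acid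
Product: 15 (1S,2S,3S,4R)-hydroxy ester: C1 carries OH and CH2O–[(E)-3-bromo-2-(TBSO-methyl)acryloyl]; C2 CH(OMe)2; C3 the (E)-CH=C(CH2OTBS)CO2CH2CH2SiMe3 group; C4 isopropyl
Conditions: Cs2CO3 (0.2 equiv), DMF, 60 °C
Reagents that add atoms: none
Why: Base-catalysed SN2 opening of the 2,2-disubstituted oxirane at its CH2 terminus by the carboxylate of 5 forms the linking ester and liberates the tertiary alcohol without touching the stereocentre.

Step 11
Reactants: 15 the hydroxy ester
Product: 16 (1S,2S,3S,4R)-hydroxy aldehyde: as 15 with C2 CHO and both CH2OTBS groups as CH2OH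
Conditions: TsOH·H2O (0.2 equiv), acetone/H2O (10:1), rt
Reagents that add atoms: water, O
Why: Acid-catalysed hydrolysis cleaves the dimethyl acetal and both primary silyl ethers in one operation while the tertiary alcohol and the esters should survive dilute acid; the aldehyde is expected to equilibrate with its seven-membered lactol.

Step 12
Reactants: 16 the hydroxy aldehyde
Product: 17 (1S,2S,3S,4R)-hydroxy acid: as 16 with C2 CO2H
Conditions: NaClO2, NaH2PO4, 2-methyl-2-butene, tBuOH/H2O, 0 °C to rt
Reagents that add atoms: sodium chlorite, [Na+].[O-]Cl=O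
Why: Pinnick oxidation converts only the aldehyde (free or as lactol) to the acid and leaves the allylic alcohols, alkenes and the vinyl bromide untouched.

Step 13
Reactants: 17 the hydroxy acid
Product: 18 2-(trimethylsilyl)ethyl (5aS,6R,9S,9aS)-9-({[(E)-3-bromo-2-(hydroxymethyl)acryloyl]oxy}methyl)-9-hydroxy-6-isopropyl-1-oxo-1,3,5a,6,7,8,9,9a-octahydro-2-benzoxepine-4-carboxylate
Conditions: 2-methyl-6-nitrobenzoic anhydride, DMAP, Et3N, CH2Cl2 (high dilution), rt
Reagents that add atoms: none
Why: Shiina lactonisation activates the single carboxylic acid as a mixed anhydride, and the cis-disposed allylic hydroxymethyl group should close the seven-membered lactone in preference to the nine-membered or β-lactone alternatives.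

Step 14
Reactants: 18 the bromo lactone
Product: 19 2-(trimethylsilyl)ethyl (5aS,6R,9S,9aS)-9-hydroxy-9-({[(E)-2-(hydroxymethyl)-3-(4,4,5,5-tetramethyl-1,3,2-dioxaborolan-2-yl)acryloyl]oxy}methyl)-6-isopropyl-1-oxo-1,3,5a,6,7,8,9,9a-octahydro-2-benzoxepine-4-carboxylate
Conditions: B2pin2, PdCl2(dppf) (5 mol %), KOAc, 1,4-dioxane, 80 °C
Reagents that add atoms: bis(pinacolato)diboron, CC1(C)OB(OC1(C)C)B1OC(C)(C)C(C)(C)O1
Why: Miyaura borylation of the electron-poor alkenyl bromide proceeds with retention of alkene geometry under weakly basic conditions that the lactone, the esters and the free alcohols should tolerate.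

Step 15
Reactants: 19 the alkenyl boronate; 11 (3S,6R)-6-isopropyl-1-oxaspiro[2.5]oct-4-ene
Product: 20 2-(trimethylsilyl)ethyl (5aS,6R,9S,9aS)-9-hydroxy-9-({[(E)-2-(hydroxymethyl)-3-[(1S,6R)-3-(hydroxymethyl)-6-isopropylcyclohex-2-en-1-yl]acryloyl]oxy}methyl)-6-isopropyl-1-oxo-1,3,5a,6,7,8,9,9a-octahydro-2-benzoxepine-4-carboxylate
Conditions: Pd2(dba)3 (2.5 mol %), PPh3 (10 mol %), K3PO4, THF/H2O (9:1), rt, excess 11
Reagents that add atoms: none
Why: Zerovalent palladium ionises the spiro vinyl oxirane 11 anti to the allylic C–O bond to give a zwitterionic π-allylpalladium alkoxide, whose alkoxide (with phosphate) activates boronate 19; transmetalation with retention of the (E) geometry and reductive elimination on the palladium-bearing face at the distal allyl terminus forge the bond (net anti-SN2′, inversion). The closest known reaction type is the Suzuki–Miyaura-type 1,4-coupling of vinyl epoxides with alkenylboron reagents (Tsuji–Trost ionisation coupled to transmetalation). No ring is closed; the oxirane is opened, its oxygen becomes the primary allylic alcohol and the double bond moves to its position in the product. The single new stereocentre (ring C1, S) is controlled by chirality transfer from the spiro carbon: because the oxygen of 11 is trans to isopropyl, the alkenyl group should enter cis to isopropyl, the contra-steric face that a substrate-controlled conjugate addition would not reach. The step needs 1,4- over 1,2-regioselectivity, secured by the fully substituted proximal allyl terminus, and chemoselectivity for the strained oxirane over the allylic lactone C–O bond, secured by the much faster ionisation of the vinyl oxirane at room temperature.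

Step 16
Reactants: 20 the 2-(trimethylsilyl)ethyl ester
Product: 21 (5aS,6R,9S,9aS)-9-hydroxy-9-({[(E)-2-(hydroxymethyl)-3-[(1S,6R)-3-(hydroxymethyl)-6-isopropylcyclohex-2-en-1-yl]acryloyl]oxy}methyl)-6-isopropyl-1-oxo-1,3,5a,6,7,8,9,9a-octahydro-2-benzoxepine-4-carboxylic acid (CNP0361406.9)
Conditions: Bu4NF, AcOH, THF, 0 °C to rt
Reagents that add atoms: none
Why: Fluoride attacks silicon and fragmentation of the 2-(trimethylsilyl)ethyl ester releases ethene and the carboxylate (fluoride-induced β-elimination), the AcOH buffer keeping the lactone, the acrylate ester and the allylic alcohols intact.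

**Compound list**

1 | ethyl 2-(hydroxymethyl)acrylate | C=C(CO)C(=O)OCC | starting material
2 | ethyl 2-{[(tert-butyldimethylsilyl)oxy]methyl}acrylate | C=C(CO[Si](C)(C)C(C)(C)C)C(=O)OCC | intermediate
3 | ethyl 2,3-dibromo-2-{[(tert-butyldimethylsilyl)oxy]methyl}propanoate (racemic, not isolated) | BrCC(Br)(CO[Si](C)(C)C(C)(C)C)C(=O)OCC | intermediate
4 | ethyl (E)-3-bromo-2-{[(tert-butyldimethylsilyl)oxy]methyl}acrylate | Br/C=C(\CO[Si](C)(C)C(C)(C)C)C(=O)OCC | intermediate
5 | (E)-3-bromo-2-{[(tert-butyldimethylsilyl)oxy]methyl}acrylic acid | Br/C=C(\CO[Si](C)(C)C(C)(C)C)C(=O)O | intermediate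
6 | 2-(trimethylsilyl)ethyl (E)-3-bromo-2-{[(tert-butyldimethylsilyl)oxy]methyl}acrylate | Br/C=C(\CO[Si](C)(C)C(C)(C)C)C(=O)OCC[Si](C)(C)C | intermediate
7 | 3-methylbutanal | CC(C)CC=O | starting material
8 | but-3-en-2-one | CC(=O)C=C | starting material
9 | (R)-2-isopropyl-5-oxohexanal (not isolated) | CC(C)[C@H](C=O)CCC(C)=O | intermediate
10 | (R)-4-isopropylcyclohex-2-en-1-one, (R)-cryptone | CC(C)[C@H]1CCC(=O)C=C1 | intermediate
11 | (3S,6R)-6-isopropyl-1-oxaspiro[2.5]oct-4-ene (oxygen trans to isopropyl) | CC(C)[C@H]1CC[C@@]2(CO2)C=C1 | intermediate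
12 | (3S,4R) triethylsilyl enol ether, alkenyl trans to isopropyl | CC(C)[C@H]1CCC(O[Si](CC)(CC)CC)=C[C@@H]1/C=C(\CO[Si](C)(C)C(C)(C)C)C(=O)OCC[Si](C)(C)C | intermediate
13 | (2R,3S,4R) 2-(dimethoxymethyl) ketone, all-trans | CC(C)[C@H]1CCC(=O)[C@@H](C(OC)OC)[C@@H]1/C=C(\CO[Si](C)(C)C(C)(C)C)C(=O)OCC[Si](C)(C)C | intermediate
14 | (1S,2S,3S,4R) spiro-oxirane of 13 | CC(C)[C@H]1CC[C@@]2(CO2)[C@@H](C(OC)OC)[C@@H]1/C=C(\CO[Si](C)(C)C(C)(C)C)C(=O)OCC[Si](C)(C)C | intermediate
15 | (1S,2S,3S,4R) hydroxy ester (tertiary OH, bromoacrylate on C1-CH2O, acetal at C2) | CC(C)[C@H]1CC[C@@](O)(COC(=O)/C(=C/Br)CO[Si](C)(C)C(C)(C)C)[C@@H](C(OC)OC)[C@@H]1/C=C(\CO[Si](C)(C)C(C)(C)C)C(=O)OCC[Si](C)(C)C | intermediate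
16 | (1S,2S,3S,4R) hydroxy aldehyde (open form of the seven-membered lactol) | CC(C)[C@H]1CC[C@@](O)(COC(=O)/C(=C/Br)CO)[C@@H](C=O)[C@@H]1/C=C(\CO)C(=O)OCC[Si](C)(C)C | intermediate
17 | (1S,2S,3S,4R) hydroxy acid | CC(C)[C@H]1CC[C@@](O)(COC(=O)/C(=C/Br)CO)[C@@H](C(=O)O)[C@@H]1/C=C(\CO)C(=O)OCC[Si](C)(C)C | intermediate
18 | (5aS,6R,9S,9aS) bromoacrylate lactone, 2-(trimethylsilyl)ethyl ester | CC(C)[C@H]1CC[C@@](O)(COC(=O)/C(=C/Br)CO)[C@H]2C(=O)OCC(C(=O)OCC[Si](C)(C)C)=C[C@H]12 | intermediate
19 | (5aS,6R,9S,9aS) alkenyl pinacol boronate lactone | CC(C)[C@H]1CC[C@@](O)(COC(=O)/C(=C/B3OC(C)(C)C(C)(C)O3)CO)[C@H]2C(=O)OCC(C(=O)OCC[Si](C)(C)C)=C[C@H]12 | intermediate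
20 | 2-(trimethylsilyl)ethyl ester of the target | CC(C)[C@H]1CC[C@@](O)(COC(=O)/C(=C/[C@@H]3C=C(CO)CC[C@@H]3C(C)C)CO)[C@H]2C(=O)OCC(C(=O)OCC[Si](C)(C)C)=C[C@H]12 | intermediate
21 | CNP0361406.9 | CC(C)[C@H]1CC[C@@](O)(COC(=O)/C(=C/[C@@H]2C=C(CO)CC[C@@H]2C(C)C)CO)[C@H]2C(=O)OCC(C(=O)O)=C[C@H]12 | target

**Step count.** Total: 16 steps. Longest linear sequence: 14 steps (steps 1–4, then 7–16).

**Steps most likely to fail**

Step 15. Transmetalation from the electron-poor alkenyl boronate may be slower than collapse of the zwitterionic π-allylpalladium alkoxide (β-hydride loss and isomerisation of the oxirane), and facial fidelity of the π-allyl intermediate may erode. The fallback sets out from 11 and moves the stereochemical information onto the ring carbon that is substituted. Palladium-catalysed 1,4-addition of acetic acid (Pd(PPh3)4, AcOH, THF, 0 °C; double inversion) should give (1R,6R)-3-(hydroxymethyl)-6-isopropylcyclohex-2-en-1-yl acetate F1, an isolable and purifiable electrophile with the acetate trans to isopropyl. Suzuki–Miyaura allyl–alkenyl cross-coupling of this acetate with 19 (Pd2(dba)3, tri(2-furyl)phosphine, KF, THF/H2O), which proceeds with inversion, comes back to the route at 20.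

Step 7. Reductive homocoupling or hydrodebromination of the electron-poor alkenyl bromide may outrun capture of the silyloxyallyl nickel species, and alkene geometry may be lost at the alkenylnickel stage. The fallback sets out from 6 and uses a preformed organometallic. Copper-catalysed halogen exchange (CuI, N,N′-dimethylethylenediamine, NaI, 1,4-dioxane, 110 °C) gives 2-(trimethylsilyl)ethyl (E)-3-iodo-2-{[(tert-butyldimethylsilyl)oxy]methyl}acrylate F2. Iodine–magnesium exchange (iPrMgCl·LiCl, THF, −78 °C) gives the alkenylmagnesium chloride F3. Conjugate addition of F3 to 10 in the presence of CuI·2LiCl (cat.) and Et3SiCl comes back to the route at 12.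

Step 10. Attack of the hindered, conjugated carboxylate on the neopentyl-type oxirane carbon may be slow, so that acid-induced rearrangement of the oxirane to an aldehyde competes; poor facial selectivity in step 9 would also surface here. The fallback sets out from 13 and avoids the oxirane. Wittig methylenation (Ph3P=CH2, THF) gives the exocyclic methylene compound F4. Dihydroxylation from the less hindered equatorial face (OsO4 cat., N-methylmorpholine N-oxide, acetone/H2O) gives the diol F5 with equatorial tertiary OH; the C2 carbon is still an acetal, so no lactone can form. Steglich acylation of the primary hydroxyl of F5 with acid 5 (DCC, DMAP) comes back to the route at 15.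

**Further compounds**

F1 | step 15 | (1R,6R)-3-(hydroxymethyl)-6-isopropylcyclohex-2-en-1-yl acetate | CC(C)[C@H]1CCC(CO)=C[C@@H]1OC(C)=O
F2 | step 7 | 2-(trimethylsilyl)ethyl (E)-3-iodo-2-{[(tert-butyldimethylsilyl)oxy]methyl}acrylate | I/C=C(\CO[Si](C)(C)C(C)(C)C)C(=O)OCC[Si](C)(C)C
F3 | step 7 | (E)-alkenylmagnesium chloride derived from F2 | Cl[Mg]/C=C(\CO[Si](C)(C)C(C)(C)C)C(=O)OCC[Si](C)(C)C
F4 | step 10 | exocyclic methylene analogue of 13 (C1 = CH2) | CC(C)[C@H]1CCC(=C)[C@@H](C(OC)OC)[C@@H]1/C=C(\CO[Si](C)(C)C(C)(C)C)C(=O)OCC[Si](C)(C)C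
F5 | step 10 | (1S,2S,3S,4R) diol (C1: equatorial OH, axial CH2OH) | CC(C)[C@H]1CC[C@@](O)(CO)[C@@H](C(OC)OC)[C@@H]1/C=C(\CO[Si](C)(C)C(C)(C)C)C(=O)OCC[Si](C)(C)C
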